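**Retrosynthetic overview**
1. The 7α-hydroxyl (SeO2 allylic hydroxylation) and the 2α-angelate go on last; the 2α,3α-diol comes from a 3β-alcohol through the 3-ketone (C2 hydroxylation, then reduction to the axial alcohol).
2. Key disconnection: rings A and B are made together from an acyclic (S)-epoxy tetraenyl acetate by a Cp2TiCl radical cascade (C4–C5 bond, then C9–C10 bond; ring A closes first and ring B second, in the same operation). The cascade also gives the 8(17)-alkene and sets C3, C5, C9 and C10.
3. The cascade substrate comes from a Z-selective Still–Gennari olefination (C5=C10; the ester carbon becomes C20), then reduction and acetylation.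
4. Aldehyde half: (R)-linalool (supplies C13 and its configuration) by E-methyl oxidation and two-carbon extension. Phosphonate half: Shi epoxidation of 5-bromo-2-methylpent-2-ene, then phosphonoacetate alkylation.
5. No ring is formed before or after the cascade.

Assumption: labdane numbering is used for all intermediates (C20 = CH2O carbon on C10, C17 = exocyclic methylene carbon); commercial (R)-(−)-linalool and the L-fructose-derived Shi ketone are taken as enantiopure.

**Route**

Step 1
Reactants: 1 (R)-(−)-linalool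
Product: 2 (2E,6R)-2,6-dimethylocta-2,7-diene-1,6-diol
Conditions: SeO2 (0.1 equiv), t-BuOOH (2 equiv), salicylic acid (cat.), CH2Cl2, rt
Reagents that add atoms: tert-butyl hydroperoxide, CC(C)(C)OO
Why: Sharpless allylic hydroxylation (SeO2 ene reaction, then [2,3]-sigmatropic shift) oxidizes only the E-methyl group of the trisubstituted alkene, the vinyl group has no allylic hydrogen, and the carbinol stereocenter (future C13, from the chiral pool) is not touched.

Step 2
Reactants: 2 (2E,6R)-2,6-dimethylocta-2,7-diene-1,6-diol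
Product: 3 (3R,6E)-8-bromo-3,7-dimethylocta-1,6-dien-3-ol
Conditions: CBr4, PPh3, CH2Cl2, −20 °C
Reagents that add atoms: carbon tetrabromide, BrC(Br)(Br)Br
Why: Appel reaction, in which bromide displaces the primary allylic alkoxyphosphonium by SN2 without allylic shift, while the hindered tertiary alcohol does not react at low temperature.

Step 3
Reactants: 3 (3R,6E)-8-bromo-3,7-dimethylocta-1,6-dien-3-ol; 4 N-tert-butylethanimine
Product: 6 (4E,8R)-8-hydroxy-4,8-dimethyldeca-4,9-dienal, via tert-butyl imine 5 (not isolated)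
Conditions: 4 (2.2 equiv), LiN(i-Pr)2 (2.2 equiv), THF, −78 °C; then 3, −78 to −30 °C; then AcOH–NaOAc buffer (pH 4.5), H2O, rt
Reagents that add atoms: water, O
Why: Metallo-enamine (aza-enolate) alkylation by SN2 at the primary allylic bromide adds the two-carbon aldehyde unit (C5, C6), one equivalent of base being spent on the hydroxyl, and the imine is hydrolysed under buffered conditions that spare the tertiary allylic alcohol and the E-alkene.

Step 4
Reactants: 7 5-bromo-2-methylpent-2-ene
Product: 8 (3S)-3-(2-bromoethyl)-2,2-dimethyloxirane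
Conditions: L-fructose-derived Shi ketone (0.3 equiv), KHSO5 (as the triple salt 2KHSO5·KHSO4·K2SO4), K2CO3, Bu4NHSO4, MeCN–dimethoxymethane/aqueous buffer (pH 10.5), 0 °C
Reagents that add atoms: potassium peroxymonosulfate, [K+].[O-]S(=O)(=O)OO
Why: Shi asymmetric epoxidation, in which the chiral dioxirane made from the ketone delivers oxygen to one face of the trisubstituted alkene through a spiro transition state, and this enantiomer of the catalyst gives the (S)-epoxide whose single stereocenter later fixes the absolute configuration of the decalin.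

Step 5
Reactants: 8 (3S)-3-(2-bromoethyl)-2,2-dimethyloxirane; 9 methyl 2-[bis(2,2,2-trifluoroethoxy)phosphoryl]acetate
Product: 10 methyl 2-[bis(2,2,2-trifluoroethoxy)phosphoryl]-4-[(2S)-3,3-dimethyloxiran-2-yl]butanoate
Conditions: NaH, NaI (cat.), DMF, 0 to 50 °C
Reagents that add atoms: none
Why: SN2 C-alkylation of the sodium phosphonoacetate anion by the primary bromide (iodide-catalysed), a soft carbanion that leaves the trisubstituted epoxide alone, and the new α-center is an epimer mixture that becomes sp2 in the next step.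

Step 6
Reactants: 10 methyl 2-[bis(2,2,2-trifluoroethoxy)phosphoryl]-4-[(2S)-3,3-dimethyloxiran-2-yl]butanoate; 6 (4E,8R)-8-hydroxy-4,8-dimethyldeca-4,9-dienal
Product: 11 methyl (2Z,6E,10R)-2-{2-[(2S)-3,3-dimethyloxiran-2-yl]ethyl}-10-hydroxy-6,10-dimethyldodeca-2,6,11-trienoate
Conditions: KN(SiMe3)2, 18-crown-6, THF, −78 °C
Reagents that add atoms: none
Why: Still–Gennari variant of the Horner–Wadsworth–Emmons olefination, in which the trifluoroethyl phosphonate with a crown-complexed potassium ion eliminates from the kinetic adduct to give the Z-enoate, so the ester carbon (future C20) is cis to the C6 chain as a trans ring fusion requires.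

Step 7
Reactants: 11 methyl (2Z,6E,10R)-2-{2-[(2S)-3,3-dimethyloxiran-2-yl]ethyl}-10-hydroxy-6,10-dimethyldodeca-2,6,11-trienoate
Product: 12 (2Z,6E,10R)-2-{2-[(2S)-3,3-dimethyloxiran-2-yl]ethyl}-6,10-dimethyldodeca-2,6,11-triene-1,10-diol
Conditions: i-Bu2AlH (3.3 equiv), CH2Cl2, −78 °C; aqueous work-up
Reagents that add atoms: none
Why: Hydride 1,2-reduction of the conjugated ester to the allylic alcohol is fast at −78 °C, where the trisubstituted epoxide and the alkenes are inert and the double-bond geometry is kept.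

Step 8
Reactants: 12 (2Z,6E,10R)-2-{2-[(2S)-3,3-dimethyloxiran-2-yl]ethyl}-6,10-dimethyldodeca-2,6,11-triene-1,10-diol
Product: 13 (2Z,6E,10R)-2-{2-[(2S)-3,3-dimethyloxiran-2-yl]ethyl}-10-hydroxy-6,10-dimethyldodeca-2,6,11-trien-1-yl acetate
Conditions: Ac2O, pyridine, DMAP (cat.), CH2Cl2, 0 °C
Reagents that add atoms: acetic anhydride, CC(=O)OC(C)=O
Why: DMAP-catalysed acylation is selective for the primary allylic alcohol over the tertiary one and puts the C20 acetate of the target in place before the rings are formed.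

Step 9
Reactants: 13 (2Z,6E,10R)-2-{2-[(2S)-3,3-dimethyloxiran-2-yl]ethyl}-10-hydroxy-6,10-dimethyldodeca-2,6,11-trien-1-yl acetate
Product: 14 (13R)-20-acetoxylabda-8(17),14-diene-3β,13-diol
Conditions: Cp2TiCl2 (2.5 equiv), Mn dust (8 equiv), THF, rt; slow addition of 13 (0.01 M); then cold 1 M HCl
Reagents that add atoms: none
Why: Nugent–RajanBabu epoxide opening by Cp2TiCl (trivalent titanium) gives the tertiary C4 radical, which closes ring A and then ring B by two 6-endo-trig radical cyclizations through a chair–chair array, so that the (S)-epoxide and the two alkene geometries fix 3β-OH, 5α-H, 10β-CH2OAc and the 9β side chain, after which the tertiary C8 radical is captured by a second Cp2TiCl and loses a β-hydride from the methyl group to give the 8(17)-alkene, while the neutral radical conditions leave the tertiary allylic alcohol and the allylic acetate alone.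

Step 10
Reactants: 14 (13R)-20-acetoxylabda-8(17),14-diene-3β,13-diol
Product: 15 (13R)-20-acetoxy-13-hydroxylabda-8(17),14-dien-3-one
Conditions: Dess–Martin periodinane, pyridine, CH2Cl2, rt
Reagents that add atoms: none
Why: Dess–Martin oxidation converts the only secondary alcohol to the ketone, the tertiary allylic alcohol cannot be oxidized, and pyridine buffers the acetic acid that is released.

Step 11
Reactants: 15 (13R)-20-acetoxy-13-hydroxylabda-8(17),14-dien-3-one
Product: 16 (13R)-20-acetoxy-2α,13-dihydroxylabda-8(17),14-dien-3-one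
Conditions: KN(SiMe3)2 (2.2 equiv), THF, −78 °C; then 2-(benzenesulfonyl)-3-phenyloxaziridine, −78 °C; AcOH quench
Reagents that add atoms: 2-(benzenesulfonyl)-3-phenyloxaziridine, O=S(=O)(N1OC1c1ccccc1)c1ccccc1
Why: Davis enolate hydroxylation, in which only C2 can be enolized (C4 is quaternary) and the oxaziridine approaches the potassium enolate from the α-face, away from the axial 10β-CH2OAc and 4β-methyl groups, to give the equatorial 2α-alcohol.

Step 12
Reactants: 16 (13R)-20-acetoxy-2α,13-dihydroxylabda-8(17),14-dien-3-one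
Product: 17 (13R)-20-acetoxylabda-8(17),14-diene-2α,3α,13-triol
Conditions: LiBH(s-Bu)3 (2.5 equiv), THF, −78 °C; aqueous quench
Reagents that add atoms: none
Why: Steric-approach-controlled ketone reduction, in which the bulky tri-sec-butylborohydride delivers hydride along the equatorial trajectory of the 4,4-dimethyl-3-ketone to give the axial 3α-alcohol (cis to the 2α-hydroxyl), and at −78 °C the acetate is not reduced.

Step 13
Reactants: 17 (13R)-20-acetoxylabda-8(17),14-diene-2α,3α,13-triol; 18 angelic acid
Product: 20 (13R)-20-acetoxy-2α-angeloyloxylabda-8(17),14-diene-3α,13-diol, via mixed anhydride 19 (not isolated)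
Conditions: 18, 2,4,6-trichlorobenzoyl chloride, Et3N, toluene, rt; then 17, 80 °C
Reagents that add atoms: 2,4,6-trichlorobenzoyl chloride, O=C(Cl)c1c(Cl)cc(Cl)cc1Cl (its aroyl group is in 19 only)
Why: Yamaguchi-type mixed-anhydride esterification run without DMAP so that the Z-enoate does not isomerize to the tiglate, the equatorial secondary 2α-hydroxyl being acylated in preference to the axial neopentyl 3α-hydroxyl and the tertiary 13-hydroxyl.

Step 14
Reactants: 20 (13R)-20-acetoxy-2α-angeloyloxylabda-8(17),14-diene-3α,13-diol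
Product: 21 (13R)-20-acetoxy-2α-angeloyloxylabda-8(17),14-diene-3α,7α,13-triol
Conditions: SeO2 (0.5 equiv), t-BuOOH, CH2Cl2, rt
Reagents that add atoms: tert-butyl hydroperoxide, CC(C)(C)OO
Why: Sharpless allylic hydroxylation with SeO2 (ene reaction from the less hindered α-face, then [2,3]-sigmatropic shift that returns the double bond to C8=C17) gives the axial 7α-alcohol, the vinyl group (no allylic hydrogen) and the electron-poor angelate being inert.

**Compound list**
1 | (R)-(−)-linalool, (3R)-3,7-dimethylocta-1,6-dien-3-ol | C=C[C@](C)(O)CCC=C(C)C | starting material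
2 | (2E,6R)-2,6-dimethylocta-2,7-diene-1,6-diol | C=C[C@](C)(O)CC/C=C(\C)CO | intermediate
3 | (3R,6E)-8-bromo-3,7-dimethylocta-1,6-dien-3-ol | C=C[C@](C)(O)CC/C=C(\C)CBr | intermediate
4 | N-tert-butylethanimine | CC=NC(C)(C)C | starting material
5 | (4E,8R)-N-tert-butyl-8-hydroxy-4,8-dimethyldeca-4,9-dien-1-imine | C=C[C@](C)(O)CC/C=C(\C)CCC=NC(C)(C)C | intermediate (not isolated)
6 | (4E,8R)-8-hydroxy-4,8-dimethyldeca-4,9-dienal | C=C[C@](C)(O)CC/C=C(\C)CCC=O | intermediate
7 | 5-bromo-2-methylpent-2-ene | CC(C)=CCCBr | starting material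
8 | (3S)-3-(2-bromoethyl)-2,2-dimethyloxirane | BrCC[C@@H]1OC1(C)C | intermediate
9 | methyl 2-[bis(2,2,2-trifluoroethoxy)phosphoryl]acetate | COC(=O)CP(=O)(OCC(F)(F)F)OCC(F)(F)F | starting material
10 | methyl 2-[bis(2,2,2-trifluoroethoxy)phosphoryl]-4-[(2S)-3,3-dimethyloxiran-2-yl]butanoate (C2 epimer mixture) | COC(=O)C(CC[C@@H]1OC1(C)C)P(=O)(OCC(F)(F)F)OCC(F)(F)F | intermediate
11 | methyl (2Z,6E,10R)-2-{2-[(2S)-3,3-dimethyloxiran-2-yl]ethyl}-10-hydroxy-6,10-dimethyldodeca-2,6,11-trienoate | C=C[C@](C)(O)CC/C=C(\C)CC/C=C(\C(=O)OC)CC[C@@H]1OC1(C)C | intermediate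
12 | (2Z,6E,10R)-2-{2-[(2S)-3,3-dimethyloxiran-2-yl]ethyl}-6,10-dimethyldodeca-2,6,11-triene-1,10-diol | C=C[C@](C)(O)CC/C=C(\C)CC/C=C(\CO)CC[C@@H]1OC1(C)C | intermediate
13 | (2Z,6E,10R)-2-{2-[(2S)-3,3-dimethyloxiran-2-yl]ethyl}-10-hydroxy-6,10-dimethyldodeca-2,6,11-trien-1-yl acetate | C=C[C@](C)(O)CC/C=C(\C)CC/C=C(\COC(C)=O)CC[C@@H]1OC1(C)C | intermediate
14 | (13R)-20-acetoxylabda-8(17),14-diene-3β,13-diol (trans-decalin: 5α-H, 9α-H, 10β-CH2OAc) | C=C[C@](C)(O)CC[C@H]1C(=C)CC[C@H]2C(C)(C)[C@@H](O)CC[C@]12COC(C)=O | intermediate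
15 | (13R)-20-acetoxy-13-hydroxylabda-8(17),14-dien-3-one | C=C[C@](C)(O)CC[C@H]1C(=C)CC[C@H]2C(C)(C)C(=O)CC[C@]12COC(C)=O | intermediate
16 | (13R)-20-acetoxy-2α,13-dihydroxylabda-8(17),14-dien-3-one | C=C[C@](C)(O)CC[C@H]1C(=C)CC[C@H]2C(C)(C)C(=O)[C@H](O)C[C@]12COC(C)=O | intermediate
17 | (13R)-20-acetoxylabda-8(17),14-diene-2α,3α,13-triol | C=C[C@](C)(O)CC[C@H]1C(=C)CC[C@H]2C(C)(C)[C@H](O)[C@H](O)C[C@]12COC(C)=O | intermediate
18 | angelic acid, (2Z)-2-methylbut-2-enoic acid | C/C=C(/C)C(=O)O | starting material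
19 | (2Z)-2-methylbut-2-enoic 2,4,6-trichlorobenzoic anhydride | C/C=C(/C)C(=O)OC(=O)c1c(Cl)cc(Cl)cc1Cl | intermediate (not isolated)
20 | (13R)-20-acetoxy-2α-angeloyloxylabda-8(17),14-diene-3α,13-diol | C=C[C@](C)(O)CC[C@H]1C(=C)CC[C@H]2C(C)(C)[C@H](O)[C@H](OC(=O)/C(C)=C\C)C[C@]12COC(C)=O | intermediate
21 | (13R)-20-acetoxy-2α-angeloyloxylabda-8(17),14-diene-3α,7α,13-triol | C=C[C@](C)(O)CC[C@H]1C(=C)[C@H](O)C[C@H]2C(C)(C)[C@H](O)[C@H](OC(=O)/C(C)=C\C)C[C@]12COC(C)=O | target

**Summary**
Total step count: 14. Longest linear sequence: 12 steps (steps 1–3 and 6–14, from 1).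

The three steps most likely to fail:

Step 9 (radical bicyclization). Ring A closure onto an unactivated alkene may lose out to early capture of the C4 radical by Cp2TiCl. The fallback sets out from ester 11 instead of acetate 13. With Cp2TiCl2 (cat.), Mn, Me3SiCl and 2,4,6-collidine in THF, the C4 radical first adds to the enoate in a fast, polarity-matched 6-endo conjugate addition, and the electrophilic α-ester radical then closes ring B onto the electron-rich C8=C9 alkene. This gives methyl (13R)-3β,13-dihydroxylabda-8(17),14-dien-20-oate F1. LiAlH4 reduces it to (13R)-labda-8(17),14-diene-3β,13,20-triol F2, and acetylation of the primary hydroxyl only (Ac2O, 2,4,6-collidine, −20 °C) comes back to the route at 14.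

Step 12 (reduction to the 3α-alcohol). The free 2α-hydroxyl may direct hydride to the wrong face, or the excess hydride may attack the acetate. The fallback sets out from 16. The 2α-hydroxyl is masked with Et3SiCl and imidazole to give (13R)-20-acetoxy-13-hydroxy-2α-(triethylsilyloxy)labda-8(17),14-dien-3-one F3, so that the reduction with LiBH(s-Bu)3 is governed by steric approach alone. This gives (13R)-20-acetoxy-2α-(triethylsilyloxy)labda-8(17),14-diene-3α,13-diol F4, and HF·pyridine removes the silyl group to come back at 17.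

Step 13 (angeloylation). Direct acylation may be slow or may isomerize the angelate to the tiglate. The fallback sets out from 17 and builds the Z-double bond on the molecule. The 2α-hydroxyl is esterified with 2-[bis(2,2,2-trifluoroethoxy)phosphoryl]propanoic acid (DCC, DMAP) to give (13R)-20-acetoxy-3α,13-dihydroxylabda-8(17),14-dien-2α-yl 2-[bis(2,2,2-trifluoroethoxy)phosphoryl]propanoate F5. Still–Gennari olefination of F5 with acetaldehyde (KN(SiMe3)2, 18-crown-6, THF, −78 °C) then gives the angelate and comes back at 20.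

**Further compounds**
F1 | step 9 | methyl (13R)-3β,13-dihydroxylabda-8(17),14-dien-20-oate | C=C[C@](C)(O)CC[C@H]1C(=C)CC[C@H]2C(C)(C)[C@@H](O)CC[C@]12C(=O)OC
F2 | step 9 | (13R)-labda-8(17),14-diene-3β,13,20-triol | C=C[C@](C)(O)CC[C@H]1C(=C)CC[C@H]2C(C)(C)[C@@H](O)CC[C@]12CO
F3 | step 12 | (13R)-20-acetoxy-13-hydroxy-2α-(triethylsilyloxy)labda-8(17),14-dien-3-one | C=C[C@](C)(O)CC[C@H]1C(=C)CC[C@H]2C(C)(C)C(=O)[C@H](O[Si](CC)(CC)CC)C[C@]12COC(C)=O
F4 | step 12 | (13R)-20-acetoxy-2α-(triethylsilyloxy)labda-8(17),14-diene-3α,13-diol | C=C[C@](C)(O)CC[C@H]1C(=C)CC[C@H]2C(C)(C)[C@H](O)[C@H](O[Si](CC)(CC)CC)C[C@]12COC(C)=O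
F5 | step 13 | (13R)-20-acetoxy-3α,13-dihydroxylabda-8(17),14-dien-2α-yl 2-[bis(2,2,2-trifluoroethoxy)phosphoryl]propanoate | C=C[C@](C)(O)CC[C@H]1C(=C)CC[C@H]2C(C)(C)[C@H](O)[C@H](OC(=O)C(C)P(=O)(OCC(F)(F)F)OCC(F)(F)F)C[C@]12COC(C)=O
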